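The readings are simulated with made-up constants.

**Slow side.** The right-handed product comes so slowly that its single readings say little against a scatter of 2 percentage points, so add them up.

the same everywhere: left-handed substrate 49 mM; right-handed substrate 49 mM; gas 1.8 mM (held)

| run | free catalyst | remark | time |
|---|---|---|---|
| south-east | 0.021 mol% | run made earlier |  |
| west | 0.06 mol% | run made earlier |  |
| dawn | 0.05 mol% |  | 3.0 d |
| dusk | 0.015 mol% |  | 3.0 d |

- south-east (time / h: left-handed product / %, right-handed product / %): 8.00: 21, 0; 15.0: 37, 0; 20.0: 44, 3; 30.0: 54, 2; 40.0: 59, 0; 48.0: 64, 6
- west (time / h: left-handed product / %, right-handed product / %): 8.00: 42, 2; 15.0: 62, 1; 20.0: 73, 3; 30.0: 80, 3; 40.0: 88, 0; 48.0: 85, 3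

(standard deviation of a reading: 2 percentage points)

- free catalyst is single-handed; left-handed substrate and right-handed substrate are mirror images of each other, charged as a racemate, each of them at the stated concentration
- the numbers in the tables scatter by 2 percentage points (one standard deviation)
- at the start none of the gas is in solution
- an excess is the difference of the two amounts in percent of their sum
- an excess is below zero if the other one leads

- which one finishes higher in excess of left-handed product over right-handed product in the product ("neither" within 2 percentage points) (dawn / dusk / neither)
- excess of left-handed product over right-handed product in the product at the end, dawn
- excess of left-handed product over right-handed product in the product at the end, dusk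

**Bench rule.** Over both runs the left-handed readings sum to 709 % and the right-handed ones to 23.0 %, a ratio of 30.8. While the two substrates stand equal, this ratio is a reading of the selectivity factor. The product excess, ratio minus one over ratio plus one, is then 93.7 %. The right-handed sum carries a scatter of 6.9 points, and one standard deviation of it either way puts this excess at 91.9 % or 95.6 %, a band that the flask itself can lie outside. If one catalyst makes both products, its loading and its age divide out of the ratio.

**The border.** The rule stops where left-handed substrate is eaten faster than it is replaced. Dawn has 0.833 of the west loading. The west ratio of 35.8 and the south-east ratio of 25.4 rest on right-handed sums that each carry a scatter of 4.9 points, so these readings cannot show whether the higher loading loses selectivity. I keep the rule for want of a better reading, and as my own reckoning I expect neither flask to lead, both near 93.7 %.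

**The forecast.** It says 92 % for dawn and 96 % for dusk, so dusk, since at high loading “the slow right-handed reaction gains share”. That differs from my reckoning.

**The flask.** Dawn gives 96.5 % and dusk 97.1 %, so the answer is neither: the gap of 0.60 points is less than the margin.

    coupling partner + free catalyst + left-handed substrate → free catalyst + left-handed product (k = 3.91 × 10⁶ /M²/h)
    free catalyst → spent catalyst (k = 0.0191 /h)
    gas ⇌ coupling partner, rate k3*(csat - [coupling partner]) (kL = 26.7 /h)
    coupling partner + free catalyst + right-handed substrate → free catalyst + right-handed product (k = 51900 /M²/h)
    left-handed substrate ⇌ right-handed substrate (k = 0.161 /h)

**Not at rest.** Both excesses stand above my 93.7 %. At 3.00 d the dusk flask still holds 25.3 % of its free catalyst and 60.7 % left-handed product. The length of the run makes no difference to its excess. A neighbour with 0.0037 mol% free catalyst reaches 21.7 % left-handed product, with excess 97.3 %. Left until 30.0 d, the dusk flask has 0 % free catalyst, 13.6 % left-handed substrate and 71.7 % left-handed product, and its excess is 97.2 %.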